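A direct plan would condense the ring B aldehyde 8-hydroxy-2,2-dimethyl-5-prenyl-2H-chromene-6-carbaldehyde A1 with 2-hydroxy-4-prenyloxyacetophenone A2 to the chalcone A3, would reduce away the enone C=C and C=O to the diarylpropane prenyl ether A4, and would finish with an aromatic Claisen rearrangement.
Its weakest steps would be: the oxidative closure of the pyran ring of A1 from a 2,3-diprenylcatechol, which would rest on no precedent; the erasure of the enone beside four other alkenes, which would cost several redox operations and add no complexity; and the rearrangement of A4 near 200 °C, whose preference for C5 over the carbon between the two oxygens would not be secured.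

The route cuts ring B at two adjacent bonds at once: C6–CH2 of the propane chain and C5–CH2 of the prenyl group. C5 of the 2,2-dimethyl-2H-chromene lies between C4a, whose C4–H blocks one side as in 1-iodonaphthalene, and the only ortho C–H, C6–H. A 5-iodochromene is thus a Catellani substrate: one palladium/norbornene operation would alkylate C6–H with the ring A propyl iodide and prenylate C5. The chain arrives as sp3 carbon, so nothing has to be reduced; the pyran ring comes from a propargyl ether rearrangement and the 1,1-dimethylallyl group from a branched-selective allylboron coupling, so no oxidative cyclisation and no prenyl ether rearrangement remain.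

Key step: step 9

Remark: kazinol K is achiral, so no stereocentre has to be set. The only geometric element, the cis C3=C4 bond of the chromene, is fixed by the ring. Compounds 1 and 10, oxetane, 3-chloro-3-methylbut-1-yne and prenylB(pin) (4,4,5,5-tetramethyl-2-(3-methylbut-2-enyl)-1,3,2-dioxaborolane) are assumed to be commercial. MOM = methoxymethyl.

Step 1
Reactants: 1 5-iodosalicylaldehyde (2-hydroxy-5-iodobenzaldehyde)
Product: 2 5-iodo-2-(methoxymethoxy)benzaldehyde
Conditions: MOMCl (1.5 equiv), i-Pr2NEt (2 equiv), CH2Cl2, 0 → 23 °C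
Reagents that add atoms: chloromethyl methyl ether, COCCl
Why: Williamson-type O-alkylation of the phenol with the reactive α-chloro ether gives an acetal that should survive all later basic and organometallic steps and marks the oxygen that becomes the C8 hydroxyl.

Step 2
Reactants: 2 5-iodo-2-(methoxymethoxy)benzaldehyde
Product: 4 5-iodo-2-(methoxymethoxy)phenol, via aryl formate 3 (not isolated)
Conditions: mCPBA (1.3 equiv), CH2Cl2, 0 → 23 °C; then K2CO3 (cat.), MeOH, 0 °C
Reagents that add atoms: 3-chloroperoxybenzoic acid, O=C(OO)c1cccc(Cl)c1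
Why: In this Baeyer–Villiger (Dakin-type) oxidation the electron-rich ortho-alkoxyaryl group migrates in preference to hydrogen, and methanolysis of the formate frees the phenol that becomes O1, meta to iodine; without strong acid the peracid should leave the aryl iodide alone.

Step 3
Reactants: 4 5-iodo-2-(methoxymethoxy)phenol
Product: 5 4-iodo-1-(methoxymethoxy)-2-[(2-methylbut-3-yn-2-yl)oxy]benzene
Conditions: 3-chloro-3-methylbut-1-yne (1.5 equiv), DBU (1.7 equiv), CuCl2·2H2O (1 mol %), MeCN, 0 → 23 °C
Reagents that add atoms: 3-chloro-3-methylbut-1-yne, C#CC(C)(C)Cl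
Why: Copper-catalysed O-propargylation of the phenoxide (through a copper acetylide-derived electrophile) forms the tertiary propargyl aryl ether faster than the tertiary chloride eliminates.

Step 4
Reactants: 5 4-iodo-1-(methoxymethoxy)-2-[(2-methylbut-3-yn-2-yl)oxy]benzene
Product: 9 5-iodo-8-(methoxymethoxy)-2,2-dimethyl-2H-chromene, via allenyl dienone 6 (not isolated), via ortho-allenylphenol 7 (not isolated), via ortho-quinone methide 8 (not isolated)
Conditions: PhNEt2, 170 °C, Ar
Reagents that add atoms: none
Why: In this aryl propargyl ether Claisen rearrangement the [3,3] shift can only end at the one free ortho carbon (the other carries OMOM), and enolisation, 1,5-hydrogen shift and oxa-6π electrocyclisation then close the pyran ring with iodine fixed at C5.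

Step 5
Reactants: 10 4,6-dibromoresorcinol (4,6-dibromobenzene-1,3-diol)
Product: 11 1,5-dibromo-2,4-bis(methoxymethoxy)benzene
Conditions: MOMCl (3 equiv), i-Pr2NEt (4 equiv), CH2Cl2, 0 → 23 °C
Reagents that add atoms: chloromethyl methyl ether, COCCl
Why: Double Williamson-type acetalisation protects both phenols of the symmetric dibromide, whose two C–Br bonds already mark the chain carbon and the 1,1-dimethylallyl carbon of ring A.

Step 6
Reactants: 11 1,5-dibromo-2,4-bis(methoxymethoxy)benzene
Product: 13 3-[5-bromo-2,4-bis(methoxymethoxy)phenyl]propan-1-ol, via aryllithium 12 (not isolated)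
Conditions: n-BuLi (1.05 equiv), THF, −78 °C; then oxetane (2 equiv), BF3·OEt2 (2 equiv), −78 °C
Reagents that add atoms: oxetane, C1COC1
Why: Bromine–lithium exchange on the symmetric dibromide should stop at the OMOM-chelated monolithium species, and its BF3-assisted SN2 opening of oxetane delivers the three-carbon chain with a terminal hydroxyl in one operation.

Step 7
Reactants: 13 3-[5-bromo-2,4-bis(methoxymethoxy)phenyl]propan-1-ol
Product: 14 3-[2,4-bis(methoxymethoxy)-5-(2-methylbut-3-en-2-yl)phenyl]propan-1-ol
Conditions: prenylB(pin) (1.5 equiv), Pd(OAc)2 (4 mol %), SPhos (8 mol %), K3PO4 (3 equiv, aq.), THF, 40 °C, Ar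
Reagents that add atoms: 4,4,5,5-tetramethyl-2-(3-methylbut-2-enyl)-1,3,2-dioxaborolane, CC(C)=CCB1OC(C)(C)C(C)(C)O1
Why: Suzuki–Miyaura coupling of a 3,3-disubstituted allylboronate in its γ-selective mode (SE2′ transmetalation, then reductive elimination from the tertiary σ-allyl before it isomerises, for which a Cy2P-biaryl ligand is chosen) forms the aryl–quaternary carbon bond exactly where the bromide sits, so the group cannot land between the two oxygens.

Step 8
Reactants: 14 3-[2,4-bis(methoxymethoxy)-5-(2-methylbut-3-en-2-yl)phenyl]propan-1-ol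
Product: 15 1-(3-iodopropyl)-2,4-bis(methoxymethoxy)-5-(2-methylbut-3-en-2-yl)benzene
Conditions: I2 (1.3 equiv), PPh3 (1.3 equiv), imidazole (2 equiv), CH2Cl2, 0 → 23 °C, dark
Reagents that add atoms: iodine, II
Why: The Appel reaction turns the primary alcohol into the iodide by SN2 displacement of the alkoxyphosphonium ion, and imidazole buffers the medium so that acetals and alkene stay intact.

Step 9
Reactants: 9 5-iodo-8-(methoxymethoxy)-2,2-dimethyl-2H-chromene; 15 1-(3-iodopropyl)-2,4-bis(methoxymethoxy)-5-(2-methylbut-3-en-2-yl)benzene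
Product: 16 6-{3-[2,4-bis(methoxymethoxy)-5-(2-methylbut-3-en-2-yl)phenyl]propyl}-8-(methoxymethoxy)-2,2-dimethyl-5-(3-methylbut-2-enyl)-2H-chromene
Conditions: Pd(OAc)2 (10 mol %), P(2-furyl)3 (22 mol %), norbornene (2 equiv), Cs2CO3 (4 equiv), H2O (5 equiv), 15 (1.5 equiv), prenylB(pin) (2 equiv, slow addition), DME, 80 °C, Ar
Reagents that add atoms: 4,4,5,5-tetramethyl-2-(3-methylbut-2-enyl)-1,3,2-dioxaborolane, CC(C)=CCB1OC(C)(C)C(C)(C)O1
Why: Proposed new method: zerovalent palladium inserts into the C5–I bond of 9, norbornene carbopalladates the aryl–palladium bond, and the norbornyl–palladium species metalates C6–H, the only ortho C–H, to a five-membered palladacycle. This palladacycle adds iodide 15 to give tetravalent palladium, reductive elimination forms the C6–CH2 bond, and the now doubly ortho-flanked arene expels norbornene by β-carbon elimination; the resulting 5-palladated chromene takes the prenyl group from the boronate and reductively eliminates at the CH2 terminus. The closest known reaction types are the Catellani ortho-alkylation of ortho-blocked aryl iodides such as 1-iodonaphthalene with ipso Suzuki–Miyaura termination by arylboronic acids, and the linear-selective coupling of prenylboronates with aryl halides; an allylboronate as terminator has not been shown. No ring is closed and no stereocentre is formed. Mono-alkylation at C6 is secured by C4a with its C4–H, which blocks the second ortho site and triggers norbornene loss after one alkylation; premature ipso prenylation should be outrun by norbornene insertion, helped by excess norbornene and slow addition of the boronate; the linear prenyl isomer is favoured because a 2,6-disubstituted aryl group cannot readily eliminate onto the tertiary allyl terminus. The vinyl, prenyl and chromene alkenes are unstrained and far poorer acceptors than norbornene, so they should stay outside the cycle.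

Step 10
Reactants: 16 6-{3-[2,4-bis(methoxymethoxy)-5-(2-methylbut-3-en-2-yl)phenyl]propyl}-8-(methoxymethoxy)-2,2-dimethyl-5-(3-methylbut-2-enyl)-2H-chromene
Product: 17 kazinol K
Conditions: HCl (3 M aq.), MeOH, 23 → 40 °C, Ar
Reagents that add atoms: none
Why: Acid-catalysed acetal exchange with methanol removes the three MOM groups; the prenyl group has no ortho hydroxyl, and the monosubstituted vinyl group and the chromene should protonate too slowly to interfere under these conditions.

Compound list
1 | 5-iodosalicylaldehyde (2-hydroxy-5-iodobenzaldehyde) | O=Cc1cc(I)ccc1O | starting material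
2 | 5-iodo-2-(methoxymethoxy)benzaldehyde | O=Cc1cc(I)ccc1OCOC | intermediate
3 | 5-iodo-2-(methoxymethoxy)phenyl formate | O=COc1cc(I)ccc1OCOC | intermediate (not isolated)
4 | 5-iodo-2-(methoxymethoxy)phenol | Oc1cc(I)ccc1OCOC | intermediate
5 | 4-iodo-1-(methoxymethoxy)-2-[(2-methylbut-3-yn-2-yl)oxy]benzene | C#CC(C)(C)Oc1cc(I)ccc1OCOC | intermediate
6 | 5-iodo-2-(methoxymethoxy)-6-(3-methylbuta-1,2-dienyl)cyclohexa-2,4-dien-1-one (racemic, transient sp3 carbon lost on enolisation) | O=C1C(OCOC)=CC=C(I)C1C=C=C(C)C | intermediate (not isolated)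
7 | 3-iodo-6-(methoxymethoxy)-2-(3-methylbuta-1,2-dienyl)phenol | CC(C)=C=Cc1c(I)ccc(OCOC)c1O | intermediate (not isolated)
8 | (6E)-5-iodo-2-(methoxymethoxy)-6-(3-methylbut-2-enylidene)cyclohexa-2,4-dien-1-one | O=C1C(OCOC)=CC=C(I)/C1=C/C=C(C)C | intermediate (not isolated)
9 | 5-iodo-8-(methoxymethoxy)-2,2-dimethyl-2H-chromene | CC1(C)C=Cc2c(I)ccc(OCOC)c2O1 | intermediate
10 | 4,6-dibromoresorcinol (4,6-dibromobenzene-1,3-diol) | Oc1cc(O)c(Br)cc1Br | starting material
11 | 1,5-dibromo-2,4-bis(methoxymethoxy)benzene | COCOc1cc(OCOC)c(Br)cc1Br | intermediate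
12 | [5-bromo-2,4-bis(methoxymethoxy)phenyl]lithium | [Li]c1cc(Br)c(OCOC)cc1OCOC | intermediate (not isolated)
13 | 3-[5-bromo-2,4-bis(methoxymethoxy)phenyl]propan-1-ol | OCCCc1cc(Br)c(OCOC)cc1OCOC | intermediate
14 | 3-[2,4-bis(methoxymethoxy)-5-(2-methylbut-3-en-2-yl)phenyl]propan-1-ol | OCCCc1cc(C(C)(C)C=C)c(OCOC)cc1OCOC | intermediate
15 | 1-(3-iodopropyl)-2,4-bis(methoxymethoxy)-5-(2-methylbut-3-en-2-yl)benzene | ICCCc1cc(C(C)(C)C=C)c(OCOC)cc1OCOC | intermediate
16 | 6-{3-[2,4-bis(methoxymethoxy)-5-(2-methylbut-3-en-2-yl)phenyl]propyl}-8-(methoxymethoxy)-2,2-dimethyl-5-(3-methylbut-2-enyl)-2H-chromene | C=CC(C)(C)c1cc(CCCc2cc(OCOC)c3c(c2CC=C(C)C)C=CC(C)(C)O3)c(OCOC)cc1OCOC | intermediate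
17 | kazinol K, 4-{3-[8-hydroxy-2,2-dimethyl-5-(3-methylbut-2-enyl)-2H-chromen-6-yl]propyl}-6-(2-methylbut-3-en-2-yl)benzene-1,3-diol (achiral) | C=CC(C)(C)c1cc(CCCc2cc(O)c3c(c2CC=C(C)C)C=CC(C)(C)O3)c(O)cc1O | target

Total step count: 10. Longest linear sequence: 6 steps (steps 1–4, 9, 10 from 1; or steps 5–8, 9, 10 from 10).

Steps most likely to fail

Step 9. The prenyl group may be transferred to the first aryl–palladium species before norbornene insertion and C6–H alkylation, the norbornyl–palladium intermediate may close onto the chromene C3=C4 bond, or norbornene may stay in the product. The two ring B bonds would then be made one after the other by halogen-selective cross-couplings. From phenol 4, bromination para to the free hydroxyl (NBS, MeCN, −20 °C) would give 4-bromo-5-iodo-2-(methoxymethoxy)phenol F1. Propargylation as in step 3 would give the aryl 1,1-dimethylpropargyl ether F2, and rearrangement as in step 4 would give 6-bromo-5-iodo-8-(methoxymethoxy)-2,2-dimethyl-2H-chromene F3. A Stille coupling at the more reactive C–I bond (prenylSnBu3, Pd(PPh3)4, DMF, 80 °C) would give 6-bromo-8-(methoxymethoxy)-2,2-dimethyl-5-(3-methylbut-2-enyl)-2H-chromene F4. Zinc insertion into iodide 15 (Zn dust, LiCl, THF) would give the alkylzinc iodide F5, and a Negishi coupling of F4 with F5 (Pd(OAc)2, SPhos, THF, 50 °C) would come back to the route at 16.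

Step 7. The allyl group may be transferred through its unsubstituted terminus, giving the linear prenyl isomer, or the bromide may be lost by protodebromination. The quaternary carbon would then be built by enolate arylation. From bromide 13, palladium-catalysed coupling with the trimethylsilyl ketene acetal of methyl isobutyrate (Pd(dba)2, P(t-Bu)3, ZnF2, DMF, 80 °C) would give methyl 2-[5-(3-hydroxypropyl)-2,4-bis(methoxymethoxy)phenyl]-2-methylpropanoate F6. Reduction with i-Bu2AlH (CH2Cl2, −78 °C) would give 2-[5-(3-hydroxypropyl)-2,4-bis(methoxymethoxy)phenyl]-2-methylpropanal F7, and Wittig methylenation (Ph3P=CH2, THF, 0 °C) would come back at 14.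

Step 10. During acetal hydrolysis the freed C4 hydroxyl of ring A may add to the 1,1-dimethylallyl group under acid, or the prenyl or chromene double bond may be hydrated. The acetals would then be exchanged for silyl ethers without Brønsted acid. From 16, Me3SiOTf and 2,2'-bipyridyl (CH2Cl2, 0 → 23 °C) would give the tris(trimethylsilyl) ether of kazinol K F8, and water or K2CO3 in MeOH would come back at 17.

Further compounds
F1 | step 9 | 4-bromo-5-iodo-2-(methoxymethoxy)phenol | Oc1cc(I)c(Br)cc1OCOC
F2 | step 9 | 1-bromo-2-iodo-5-(methoxymethoxy)-4-[(2-methylbut-3-yn-2-yl)oxy]benzene | C#CC(C)(C)Oc1cc(I)c(Br)cc1OCOC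
F3 | step 9 | 6-bromo-5-iodo-8-(methoxymethoxy)-2,2-dimethyl-2H-chromene | CC1(C)C=Cc2c(I)c(Br)cc(OCOC)c2O1
F4 | step 9 | 6-bromo-8-(methoxymethoxy)-2,2-dimethyl-5-(3-methylbut-2-enyl)-2H-chromene | CC1(C)C=Cc2c(CC=C(C)C)c(Br)cc(OCOC)c2O1
F5 | step 9 | {3-[2,4-bis(methoxymethoxy)-5-(2-methylbut-3-en-2-yl)phenyl]propyl}zinc iodide | I[Zn]CCCc1cc(C(C)(C)C=C)c(OCOC)cc1OCOC
F6 | step 7 | methyl 2-[5-(3-hydroxypropyl)-2,4-bis(methoxymethoxy)phenyl]-2-methylpropanoate | COC(=O)C(C)(C)c1cc(CCCO)c(OCOC)cc1OCOC
F7 | step 7 | 2-[5-(3-hydroxypropyl)-2,4-bis(methoxymethoxy)phenyl]-2-methylpropanal | O=CC(C)(C)c1cc(CCCO)c(OCOC)cc1OCOC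
F8 | step 10 | tris(trimethylsilyl) ether of kazinol K | C=CC(C)(C)c1cc(CCCc2cc(O[Si](C)(C)C)c3c(c2CC=C(C)C)C=CC(C)(C)O3)c(O[Si](C)(C)C)cc1O[Si](C)(C)C
A1 | direct plan | 8-hydroxy-2,2-dimethyl-5-(3-methylbut-2-enyl)-2H-chromene-6-carbaldehyde | O=Cc1cc(O)c2OC(C)(C)C=Cc2c1CC=C(C)C
A2 | direct plan | 1-[2-hydroxy-4-(3-methylbut-2-enyloxy)phenyl]ethanone | CC(=O)c1ccc(OCC=C(C)C)cc1O
A3 | direct plan | (E)-1-[2-hydroxy-4-(3-methylbut-2-enyloxy)phenyl]-3-[8-hydroxy-2,2-dimethyl-5-(3-methylbut-2-enyl)-2H-chromen-6-yl]prop-2-en-1-one | CC(C)=CCOc1ccc(C(=O)/C=C/c2cc(O)c3OC(C)(C)C=Cc3c2CC=C(C)C)c(O)c1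
A4 | direct plan | 6-{3-[2-hydroxy-4-(3-methylbut-2-enyloxy)phenyl]propyl}-2,2-dimethyl-5-(3-methylbut-2-enyl)-2H-chromen-8-ol | CC(C)=CCOc1ccc(CCCc2cc(O)c3OC(C)(C)C=Cc3c2CC=C(C)C)c(O)c1
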